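**Retrosynthetic overview**
- The target comes from its 4'-O-acetate by neutral deacetylation (last step).
- The acetate comes from an acyclic (S)-aldol adduct and a prenylated dimethoxybutenolide in one flask. The silyl ether oxygen closes ring C (a dihydropyranone); the silyloxyfuran made from the butenolide then adds to C8a and closes onto C4a in a [4+2] sense, and loss of silanol aromatizes ring A.
- The (S)-aldol adduct comes from 4-acetoxybenzaldehyde and Danishefsky's diene by a catalytic asymmetric Mukaiyama aldol reaction, which sets C2.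
- The butenolide comes from C5-prenylation of 3,4-dimethoxyfuran-2(5H)-one, itself made from methyl methoxyacetate and methyl glycolate (Dieckmann closure, O-methylation).
- Ring order: ring B is bought; rings C and A are formed together in the key step.

Assumption: the SMILES descriptor is read as (2S), and the 2:1 (S)-BINOL/Ti(OiPr)4 catalyst is taken to attack the Si face of the aryl aldehyde as it does with benzaldehyde (otherwise (R)-BINOL is used).

**Step 1**
Reactants: 1 methyl methoxyacetate; 2 methyl glycolate
Product: 4 butenolide 3,4-dimethoxyfuran-2(5H)-one, via potassium 3-methoxytetronate 3 (not isolated)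
Conditions: KOtBu (2.2 equiv), DMF, 0 °C → rt; then Me2SO4 (2.5 equiv), rt
Reagents that add atoms: dimethyl sulfate, COS(=O)(=O)OC
Why: Alkoxide exchange places the methoxyacetyl group on the glycolate oxygen, the ester enolate closes the five-membered ring by Dieckmann (Lacey-type) condensation driven by the stable tetronate salt, and hard O-methylation of that salt in DMF goes to the C4 oxygen as in the standard preparation of methyl tetronate (no stereocenter).

**Step 2**
Reactants: 4 butenolide 3,4-dimethoxyfuran-2(5H)-one; 5 prenyl bromide (1-bromo-3-methylbut-2-ene)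
Product: 6 (±)-3,4-dimethoxy-5-(3-methylbut-2-en-1-yl)furan-2(5H)-one
Conditions: LiN(iPr)2 (1.05 equiv), THF, −78 °C; then 5, −78 → −20 °C
Reagents that add atoms: none
Why: γ-Deprotonation gives the lithium 2-furanolate, which is alkylated at C5 (C3 is blocked and attack there would break the vinylogous carbonate) by SN2 on the primary allylic bromide, so the prenyl group is not transposed; the new center is racemic and is destroyed in step 4.

**Step 3**
Reactants: 7 4-formylphenyl acetate (4-acetoxybenzaldehyde); 8 Danishefsky's diene, (E)-1-methoxy-3-(trimethylsilyloxy)buta-1,3-diene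
Product: 9 4-[(1S,4E)-5-methoxy-3-oxo-1-(trimethylsilyloxy)pent-4-en-1-yl]phenyl acetate
Conditions: (S)-BINOL (20 mol %), Ti(OiPr)4 (10 mol %), 4 Å MS, Et2O, −20 °C; filtration and evaporation, no acid
Reagents that add atoms: none
Why: The BINOL/Ti(OiPr)4 catalyst (Keck type) runs the Mukaiyama aldol pathway of Danishefsky's diene with silyl transfer to the aldolate, so the acyclic β-silyloxy β'-methoxyvinyl ketone is released, and the (S)-ligand directs attack to the Si face of the aldehyde, which sets the S carbinol that becomes C2.

**Step 4**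
Reactants: 6 (±)-3,4-dimethoxy-5-(3-methylbut-2-en-1-yl)furan-2(5H)-one; 9 4-[(1S,4E)-5-methoxy-3-oxo-1-(trimethylsilyloxy)pent-4-en-1-yl]phenyl acetate
Product: 13 4-[(2S)-5-hydroxy-6,7-dimethoxy-8-(3-methylbut-2-en-1-yl)-4-oxochroman-2-yl]phenyl acetate, via silyloxyfuran 10 (not isolated), via dihydropyranone 11 (not isolated), via oxa-bridged adduct 12 (not isolated)
Conditions: 6 (1.3 equiv), Et3N (1.35 equiv), TMSOTf (1.7 equiv), CH2Cl2, 0 °C; then 9, −78 → 0 °C; aq. NaHCO3
Reagents that add atoms: none
Why: Proposed new method: TMSOTf first closes ring C, because the silyl ether oxygen of 9 adds to the activated β-methoxy enone and methoxytrimethylsilane leaves to give 11 as its 4-silyloxypyrylium ion; the prenyl-bearing carbon of silyloxyfuran 10 then attacks C8a (vinylogous Mukaiyama–Michael), the resulting C4 enol silane closes onto the O-silylated lactonium carbon (Mukaiyama–Claisen, overall a stepwise [4+2]) to give 12, and ketal collapse with loss of trimethylsilanol across C8–C8a aromatizes ring A with 5-OH next to the ketone and prenyl next to the ring oxygen; the closest known reaction types are the acid-induced cyclization of Danishefsky aldol adducts, silyl triflate-mediated conjugate addition to dihydropyranones and the phenol synthesis from 2-silyloxyfurans and electron-poor alkenes (a silyl version of the Hauser–Kraus annulation), and the C2–O bond is never broken, so the S configuration is kept (the electron-poor acetoxyphenyl group disfavors benzylic ionization).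

**Step 5**
Reactants: 13 4-[(2S)-5-hydroxy-6,7-dimethoxy-8-(3-methylbut-2-en-1-yl)-4-oxochroman-2-yl]phenyl acetate
Product: 14 (2S)-5-hydroxy-2-(4-hydroxyphenyl)-6,7-dimethoxy-8-(3-methylbut-2-en-1-yl)chroman-4-one
Conditions: NH4OAc, MeOH/H2O (4:1), rt
Reagents that add atoms: none
Why: Ammonium acetate in aqueous methanol cleaves aryl acetates at about neutral pH (mild acyl transfer), which avoids both the base-induced retro-oxa-Michael ring opening that racemizes flavanones and acid that would attack the prenyl group, so C2 stays S.

**Compound list**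
1 | methyl methoxyacetate | COCC(=O)OC | starting material
2 | methyl glycolate | OCC(=O)OC | starting material
3 | potassium 3-methoxytetronate (potassium 4-methoxy-5-oxo-2,5-dihydrofuran-3-olate) | COC1=C([O-])COC1=O.[K+] | intermediate
4 | 3,4-dimethoxyfuran-2(5H)-one | COC1=C(OC)COC1=O | intermediate
5 | prenyl bromide (1-bromo-3-methylbut-2-ene) | CC(C)=CCBr | starting material
6 | (±)-3,4-dimethoxy-5-(3-methylbut-2-en-1-yl)furan-2(5H)-one | COC1=C(OC)C(CC=C(C)C)OC1=O | intermediate
7 | 4-formylphenyl acetate | CC(=O)Oc1ccc(C=O)cc1 | starting material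
8 | Danishefsky's diene, (E)-1-methoxy-3-(trimethylsilyloxy)buta-1,3-diene | CO/C=C/C(=C)O[Si](C)(C)C | starting material
9 | 4-[(1S,4E)-5-methoxy-3-oxo-1-(trimethylsilyloxy)pent-4-en-1-yl]phenyl acetate | C[Si](C)(C)O[C@H](c1ccc(OC(C)=O)cc1)CC(=O)/C=C/OC | intermediate
10 | 3,4-dimethoxy-5-(3-methylbut-2-en-1-yl)-2-(trimethylsilyloxy)furan | COc1c(OC)c(CC=C(C)C)oc1O[Si](C)(C)C | intermediate
11 | 4-[(2S)-4-oxo-3,4-dihydro-2H-pyran-2-yl]phenyl acetate | C1=CO[C@H](c2ccc(OC(C)=O)cc2)CC1=O | intermediate
12 | 4-[(2S)-5,8-epoxy-6,7-dimethoxy-8-(3-methylbut-2-en-1-yl)-4-oxo-5-(trimethylsilyloxy)-4a,5,8,8a-tetrahydrochroman-2-yl]phenyl acetate (mixture at C4a, C5, C8, C8a) | COC1=C(OC)C2(CC=C(C)C)OC1(O[Si](C)(C)C)C1C2O[C@H](c2ccc(OC(C)=O)cc2)CC1=O | intermediate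
13 | 4-[(2S)-5-hydroxy-6,7-dimethoxy-8-(3-methylbut-2-en-1-yl)-4-oxochroman-2-yl]phenyl acetate | COc1c(O)c2c(c(CC=C(C)C)c1OC)O[C@H](c1ccc(OC(C)=O)cc1)CC2=O | intermediate
14 | (2S)-5-hydroxy-2-(4-hydroxyphenyl)-6,7-dimethoxy-8-(3-methylbut-2-en-1-yl)chroman-4-one | COc1c(O)c2c(c(CC=C(C)C)c1OC)O[C@H](c1ccc(O)cc1)CC2=O | target

**Total step count:** 5 (convergent: steps 1–2 make the ring-A fragment, step 3 the chiral fragment).
**Longest linear sequence:** 4 steps (1, 2, 4, 5).

**Steps most likely to fail, with fallbacks**

Step 4 is the most uncertain: the cascade may stop after the Michael addition if the enol silane does not close onto the lactone, or the prenyl group may suffer under the silyl triflate. The fallback sets out from 9 and 6 and replaces silyl-cation chemistry by an enolate annulation on the isolated pyranone. Compound 9 is cyclized with CF3CO2H in CH2Cl2 at 0 °C to dihydropyranone 11, which is now isolated. Butenolide 6 is deprotonated with LiN(SiMe3)2 in THF at −78 °C, and the lithium furanolate is added to 11 in a Hauser–Kraus-type Michael–Dieckmann sequence. A buffered quench gives (2S)-2-(4-acetoxyphenyl)-5,8-dihydroxy-6,7-dimethoxy-8-(3-methylbut-2-en-1-yl)-2,3,8,8a-tetrahydro-4H-chromen-4-one F1. PPTS in toluene then removes water across C8–C8a, and the sequence comes back to the route at 13.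

Step 1 may fail through ester self-condensation in the one-pot transesterification/Dieckmann reaction or through methylation at the wrong tetronate oxygen. The fallback sets out from 1 and fixes the enol ether before the ring is closed. The enolate of 1 (LiN(iPr)2, 2 equiv, THF, −78 °C) is acylated with chloroacetyl chloride to give methyl 4-chloro-2-methoxy-3-oxobutanoate F2. Trimethyl orthoformate with catalytic H2SO4 converts it into methyl 4-chloro-2,3-dimethoxybut-2-enoate F3. Heating F3 neat at about 140 °C closes the lactone with loss of chloromethane, as in the technical synthesis of methyl tetronate, and the sequence comes back to the route at 4.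

Step 2 may give C3- or double alkylation of the furanolate. The fallback sets out from 2 and 5 and installs the prenyl group before the ring exists. The dianion of 2 (LiN(iPr)2, 2.2 equiv, THF/DMPU, −78 °C) is alkylated with 5 to give methyl 2-hydroxy-5-methylhex-4-enoate F4. Acylation with methoxyacetyl chloride and pyridine gives methyl 2-(2-methoxyacetoxy)-5-methylhex-4-enoate F5. Dieckmann closure with LiN(SiMe3)2 gives 4-hydroxy-3-methoxy-5-(3-methylbut-2-en-1-yl)furan-2(5H)-one F6. O-Methylation with Me2SO4 and K2CO3 in acetone then comes back to the route at 6.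

**Further compounds**
F1 | step 4 | (2S)-2-(4-acetoxyphenyl)-5,8-dihydroxy-6,7-dimethoxy-8-(3-methylbut-2-en-1-yl)-2,3,8,8a-tetrahydro-4H-chromen-4-one (mixture at C8, C8a) | COC1=C(OC)C(O)(CC=C(C)C)C2O[C@H](c3ccc(OC(C)=O)cc3)CC(=O)C2=C1O
F2 | step 1 | methyl 4-chloro-2-methoxy-3-oxobutanoate | COC(C(=O)CCl)C(=O)OC
F3 | step 1 | methyl 4-chloro-2,3-dimethoxybut-2-enoate | COC(=O)C(OC)=C(OC)CCl
F4 | step 2 | methyl 2-hydroxy-5-methylhex-4-enoate (racemic) | COC(=O)C(O)CC=C(C)C
F5 | step 2 | methyl 2-(2-methoxyacetoxy)-5-methylhex-4-enoate (racemic) | COCC(=O)OC(CC=C(C)C)C(=O)OC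
F6 | step 2 | 4-hydroxy-3-methoxy-5-(3-methylbut-2-en-1-yl)furan-2(5H)-one (racemic) | COC1=C(O)C(CC=C(C)C)OC1=O
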